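At 12 h, what does the flask hold?

| setting | Friday's | Thursday's | flask |
|---|---|---|---|
| free monomer | 13 mM | 52 mM | 26 mM |
| initiator | 0.62 mM | 0.62 mM | 0.62 mM |
| remark | run made earlier | run made earlier |  |
| time |  |  | 12 h |

| run | time / h | monomer in chains / % | free monomer / % |
|---|---|---|---|
| Friday's | 1.50 | 0.5 | 99.2 |
| Friday's | 3.00 | 1.7 | 98.2 |
| Friday's | 5.00 | 2.6 | 97.2 |
| Friday's | 6.00 | 3.5 | 96.3 |
| Friday's | 8.00 | 4.6 | 95.2 |
| Friday's | 10.0 | 5.7 | 94.6 |
| Friday's | 12.0 | 7.4 | 93.2 |
| Thursday's | 1.00 | 1.5 | 99.4 |
| Thursday's | 1.33 | 1.6 | 98.5 |
| Thursday's | 2.00 | 3.7 | 96.1 |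
| Thursday's | 3.00 | 6.2 | 93.5 |
| Thursday's | 5.00 | 13.2 | 86.8 |
| Thursday's | 8.00 | 22.5 | 77.7 |
| Thursday's | 12.0 | 32.9 | 67.2 |

(standard deviation of a reading: 0.3 percentage points)

- average number of monomer units in a chain (chains begun, living or dead) at 12 h
- part of the free monomer that has reacted at 12 h

- the average divides the monomer in chains by the number of chains begun, living and dead together
- the earlier runs were read with a standard deviation of 0.3 percentage points
- the earlier runs do not show the number of chains; that part of a forecast is a guess

Examiner: What do the runs show late on?

Candidate: Take one window in both, 8.00 h to 12.0 h. Thursday's run loses 1.36 mM h⁻¹ of free monomer around 37.7 mM. Friday's run loses 0.0650 mM h⁻¹ around 12.2 mM. That is 20.9 times the rate for 3.09 times the monomer.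

Examiner: What rule fits that?

Candidate: Freeze the living ends: I assume both windows hold about equal numbers of them. Net loss then goes with [free monomer] minus a constant, and the two windows put that constant at 11.0 mM. Call it the floor, the [free monomer] at which net loss stops; the usual term is equilibrium monomer concentration.

Examiner: Friday's drop is small. Is that safe?

Candidate: Not very. It is 2 percentage points, with 0.3 points on each reading, so the floor is a rough reading.

Examiner: And the flask?

Candidate: Its initiator charge and hours match Thursday's run. I assume its living ends match that run's too, so I carry over that run's fall in the excess over the floor, a logarithm of 0.537. The flask's excess starts at 15.0 mM, so its [free monomer] ends near 19.8 mM. My c is 24.0%. One chain per initiator, a guess, gives a dp of 10.1.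

The forecast says 15.5% and a dp of 15, reasoning “Interpolating geometrically to 26 mM gives about 0.014 per hour”. My c stands higher, and my dp lower.

The flask gives 21.5% and a dp of 9.67.

free monomer + living end → monomer in chains + living end, rate k1*[living end]*[free monomer] (k = 0.0240 M⁻¹ s⁻¹); monomer in chains + living end → free monomer + living end, rate k2*[living end] as long as [monomer in chains] is above zero (k = 2.70 × 10⁻⁴ s⁻¹); free monomer + initiator → living end + monomer in chains (k = 0.00270 M⁻¹ s⁻¹) At 12.0 h the flask makes monomer in chains 1.83 times faster than it uses it up, each step taken net. The floor, a rough reading, puts the end of the flask's charge near 57.8% reacted. The same flask left until 50.0 h has reacted 52.1%, and its [free monomer] of 12.5 mM stands 1.48 mM above the floor.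

(All runs were computed with made-up constants.)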